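(The constants used here stand for no real mixture; the result is computed.)

I began with the balance.

starting material 0.020 M; reagent 0.0400 M; catalyst 40 µM; time 1.5 h

    starting material + reagent + catalyst → catalyst + target (k1 = 78900 M⁻² min⁻¹)
    target + catalyst ⇌ isomer of the product + catalyst, rate k2*[catalyst]*[target] forward; the back reaction follows from the equilibrium constant (K2 = 1.0, k2 = 7850 M⁻¹ min⁻¹)
    crystals ⇌ target, rate k3*(cs3 - [target]) while solid is left; crystals form when [target] > cs3 (cs3 = 14 mM, k3 = 1.94 min⁻¹)

- ochre: doubling the solubility in step 3, all else as stated
- grey: doubling the dissolution coefficient of step 3, all else as stated
- green: doubling the amount of reagent, all else as stated
- violet: doubling the amount of catalyst, all else as stated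

- target is meant together with its crystals
- solid, in amounts per volume of the solution: crystals
- run time (flask): 1.5 h

1. target and crystals together at 1.5 h, in percent of the starting material charged
2. the change that raises the amount of target and crystals together at 1.5 h, in percent of the starting material charged most ("none" if none brings more than 2 percentage points) (ochre / grey / green / violet / none)
3. amount of target and crystals together at 1.5 h, in percent of the starting material charged, after ochre

The quantity I carried was the split f, the share of converted starting material that stands as target once the isomerisation has balanced, K/(1+K), with K its equilibrium constant: 0.500. With K at 1.0, the symmetric case, that is half, the zero of my scale.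

I took two extreme versions of the flask. In the first, the isomerisation balanced at once, so dissolved target topped out at f times the charge, 10.0 mM, less than the solubility of 14 mM, and no crystals formed. In the second, the isomerisation was absent, so the charge of 0.020 M could pass that solubility, crystals formed, and y equalled the conversion.

The real flask lay between them. The lag, target minus isomer of the product, was fed by the first step at 2.52 mM min⁻¹ at most, its starting rate, and relaxed at 0.628 min⁻¹. So the lag stayed below their ratio, and dissolved target stayed below 12.0 mM, still less than the solubility. The relaxation half-time of 1.10 min is far shorter than the 1.5 h run, so I placed the end of the run at the first extreme, with y equal to f times the conversion.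

Starting material is the limiting reagent, and integrating the first step with the catalyst unchanged left a fraction 0.171 % of it. I therefore committed to y = 49.9 %, and to the same after ochre, 49.9 %, since ochre acts on crystals I did not expect. Green and violet can add at most f times that remainder, 0.086 percentage points, less than the 2 points margin, so my choice was none.

The forecast gave 49.9 % (range 49.7 % to 50.1 %), 49.9 % after ochre and none as the best change, saying “never reaching 14 mM, and no crystals form”. My ceiling stood above its peak of 10 mM, though both lay under the solubility.

The flask gave 49.9 %, 49.9 % after ochre, and none as the best change. Its crystals at 1.50 h read 0 %. Two changes tried took y away from the forecast: with the other amounts and the time held, y had moved by 5 points at 0.0221 M of reagent, and likewise at 0.0331 M of starting material. The neighbour flask with 0.010 M of reagent kept 51.5 % of its starting material, so f times the converted part gives 24.2 %, and that flask held 24.3 %.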